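**Plan**

1. Numbering: C7 is the benzylic carbinol carbon on ring A (the 4-glyceryloxy-3,5-dimethoxyphenyl ring), C8 the aryloxy-bearing carbon, C9 the CH2OH carbon; ring B is the 2,6-dimethoxy-4-(3-hydroxypropyl)phenoxy ring.
2. Retrosynthetic cuts, in order: three O-benzyl groups; the C7–O and side-chain terminal C–O bonds (both from C–B); ring A C1–C7 (aryl shift from boron to carbon); C7–C8 (CHCl insertion); the C8–O bond to ring B; C8–C9 (CHCl insertion); the glyceryl ether C–O of ring A.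
3. Forward: the C9→C8→C7 chain grows on one boron atom (BnOCH2–B, insert C8, put the ring B phenoxide on C8, insert C7). Ring A is then delivered to C7 from a borate and both C–B bonds are oxidised; no ring is built, both arenes are bought.
4. Enabling feature: C7 is a secondary carbinol carbon between ring A C1 and the O-aryl carbon C8. Its OH is the oxidation product of a C7–B bond, and a chloride on the same carbon lets ring A C1 shift from B to C7 with inversion.
5. Stereochemistry: one (S,S)-1,2-dicyclohexylethane-1,2-diol ester on boron fixes each C–Cl centre on insertion; substitution inverts and oxidation retains, giving (7R,8R), threo.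

Key step: step 6

Remark on the chemistry: the sense of induction relied on is that of C2-symmetric (S,S)-1,2-diol boronic esters, whose LiCHCl2 insertion gives the (R) α-chloride when the migrated carbon outranks boron.

**Route**

Step 1
Reactants: 1 4-bromo-2,6-dimethoxyphenol; 2 1,3-bis(benzyloxy)propan-2-ol
Product: 3 2-{[1,3-bis(benzyloxy)propan-2-yl]oxy}-5-bromo-1,3-dimethoxybenzene
Conditions: PPh3, DIAD, THF (concentrated), 0 °C → 40 °C
Reagents that add atoms: none
Why: Mitsunobu etherification, in which the acidic phenol protonates the betaine and its phenoxide displaces the oxyphosphonium group of the achiral secondary alcohol, installs the whole protected glyceryl ether without touching the aryl bromide.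

Step 2
Reactants: 4 potassium [(benzyloxy)methyl]trifluoroborate; 5 (1S,2S)-1,2-dicyclohexylethane-1,2-diol
Product: 6 (4S,5S)-2-[(benzyloxy)methyl]-4,5-dicyclohexyl-1,3,2-dioxaborolane
Conditions: TMSCl, MeCN, rt
Reagents that add atoms: none
Why: Fluorophile-assisted boronic ester formation, in which chlorotrimethylsilane strips fluoride from boron as Me3SiF and the diol esterifies the resulting halo borane, brings in C9 and the chiral director as a very stable C2-symmetric dioxaborolane.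

Step 3
Reactants: 6 (4S,5S)-2-[(benzyloxy)methyl]-4,5-dicyclohexyl-1,3,2-dioxaborolane
Product: 8 (4S,5S)-2-[(1R)-2-(benzyloxy)-1-chloroethyl]-4,5-dicyclohexyl-1,3,2-dioxaborolane, via lithium dichloromethylborate 7 (not isolated)
Conditions: CH2Cl2, n-BuLi, THF, −100 °C; then 6; ZnCl2, −100 °C → rt
Reagents that add atoms: dichloromethane, ClCCl (delivered as LiCHCl2)
Why: Matteson homologation, in which LiCHCl2 adds to boron and the CH2OBn group shifts from boron to carbon with loss of one of the two diastereotopic chlorides, should give the (1R) C8–Cl centre because the (S,S)-diol together with ZnCl2 selects which chloride leaves.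

Step 4
Reactants: 8 (4S,5S)-2-[(1R)-2-(benzyloxy)-1-chloroethyl]-4,5-dicyclohexyl-1,3,2-dioxaborolane; 9 4-allyl-2,6-dimethoxyphenol
Product: 11 (4S,5S)-2-[(1S)-1-(4-allyl-2,6-dimethoxyphenoxy)-2-(benzyloxy)ethyl]-4,5-dicyclohexyl-1,3,2-dioxaborolane, via sodium phenolate 10 (not isolated)
Conditions: 9 (slight excess over base), NaH, THF, 0 °C; then 8, THF–DMSO, rt
Reagents that add atoms: none
Why: Nucleophilic substitution of an α-chloro boronic ester by an oxygen nucleophile, invertive whether it runs by direct SN2 at the boron-activated carbon or by B→C shift of boron-bound aryloxide, sets the C8–O aryl ether in the configuration of the target (descriptor 1S here because boron ranks below C9).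

Step 5
Reactants: 11 (4S,5S)-2-[(1S)-1-(4-allyl-2,6-dimethoxyphenoxy)-2-(benzyloxy)ethyl]-4,5-dicyclohexyl-1,3,2-dioxaborolane
Product: 13 (4S,5S)-2-[(1R,2R)-2-(4-allyl-2,6-dimethoxyphenoxy)-3-(benzyloxy)-1-chloropropyl]-4,5-dicyclohexyl-1,3,2-dioxaborolane, via lithium dichloromethylborate 12 (not isolated)
Conditions: CH2Cl2, n-BuLi, THF, −100 °C; then 11; ZnCl2, −100 °C → rt
Reagents that add atoms: dichloromethane, ClCCl (delivered as LiCHCl2)
Why: A second Matteson homologation, in which C8 migrates from boron to the carbenoid carbon with retention and the same (S,S)-diol again selects the leaving chloride, should give the (1R) C7–Cl centre while ZnCl2 binds free chloride and suppresses epimerisation.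

Step 6
Reactants: 3 2-{[1,3-bis(benzyloxy)propan-2-yl]oxy}-5-bromo-1,3-dimethoxybenzene; 13 (4S,5S)-2-[(1R,2R)-2-(4-allyl-2,6-dimethoxyphenoxy)-3-(benzyloxy)-1-chloropropyl]-4,5-dicyclohexyl-1,3,2-dioxaborolane
Product: 16 (4S,5S)-2-[(1R,2S)-2-(4-allyl-2,6-dimethoxyphenoxy)-3-(benzyloxy)-1-(4-{[1,3-bis(benzyloxy)propan-2-yl]oxy}-3,5-dimethoxyphenyl)propyl]-4,5-dicyclohexyl-1,3,2-dioxaborolane, via arylmagnesium bromide 14 (not isolated), via magnesium arylborate 15 (not isolated)
Conditions: 3, Mg, THF, 40 °C; then 13, THF, −78 °C → rt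
Reagents that add atoms: none
Why: The aryl Grignard reagent 14 adds to the vacant boron orbital of 13 to give the tetracoordinate arylborate 15, in which ring A C1 migrates from boron to the adjacent carbon C7 antiperiplanar to the C7–Cl bond and expels chloride (1,2-metallate rearrangement), so that the C1–C7 bond forms with inversion at C7. The closest known reaction type is the substitution of α-chloro boronic esters by Grignard reagents in the Matteson homologation sequence. No ring is closed. The new stereocenter C7 is controlled by the configuration of the C7–Cl carbon of 13, itself fixed by the (S,S)-dicyclohexylethanediol ester in step 5, because the shift is stereospecific (inversion at C7, no change at C8). The step needs aryl migration with loss of chloride to win over β-elimination of the C8 aryloxide and over migration of a ring oxygen; this should be secured by chloride being the far better leaving group once bound to Mg(II), by the high migratory aptitude of the electron-rich aryl group, by the low migratory tendency of the dioxaborolane oxygens, and by forming the borate at −78 °C before slow warming.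

Step 7
Reactants: 16 (4S,5S)-2-[(1R,2S)-2-(4-allyl-2,6-dimethoxyphenoxy)-3-(benzyloxy)-1-(4-{[1,3-bis(benzyloxy)propan-2-yl]oxy}-3,5-dimethoxyphenyl)propyl]-4,5-dicyclohexyl-1,3,2-dioxaborolane
Product: 18 (1R,2R)-3-(benzyloxy)-1-(4-{[1,3-bis(benzyloxy)propan-2-yl]oxy}-3,5-dimethoxyphenyl)-2-[4-(3-hydroxypropyl)-2,6-dimethoxyphenoxy]propan-1-ol, via B-alkyl-9-BBN adduct 17 (not isolated)
Conditions: 9-BBN, THF, 0 °C → rt; then NaBO3·4H2O, THF–H2O, rt
Reagents that add atoms: sodium perborate, [Na+].[Na+].O[B-]1(O)OO[B-](O)(O)OO1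
Why: Brown hydroboration–oxidation, in which 9-BBN adds anti-Markovnikov to the allyl group only and mild perborate then oxidises both the primary C–B bond and the C7–B bond, should give the (7R) carbinol because C7 migrates from boron to oxygen with retention.

Step 8
Reactants: 18 (1R,2R)-3-(benzyloxy)-1-(4-{[1,3-bis(benzyloxy)propan-2-yl]oxy}-3,5-dimethoxyphenyl)-2-[4-(3-hydroxypropyl)-2,6-dimethoxyphenoxy]propan-1-ol
Product: 19 (1R,2R)-1-{4-[(1,3-dihydroxypropan-2-yl)oxy]-3,5-dimethoxyphenyl}-2-[4-(3-hydroxypropyl)-2,6-dimethoxyphenoxy]propane-1,3-diol (target)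
Conditions: H2 (1 atm), Pd(OH)2/C, EtOAc–MeOH, rt
Reagents that add atoms: none
Why: Catalytic hydrogenolysis of the three O-benzyl ethers under neutral conditions should leave the aryl ethers, the benzylic C7–OH and both stereocenters untouched.

**Compound list**

1 | 4-bromo-2,6-dimethoxyphenol | COc1cc(Br)cc(OC)c1O | starting material
2 | 1,3-bis(benzyloxy)propan-2-ol | OC(COCc1ccccc1)COCc1ccccc1 | starting material
3 | 2-{[1,3-bis(benzyloxy)propan-2-yl]oxy}-5-bromo-1,3-dimethoxybenzene | COc1cc(Br)cc(OC)c1OC(COCc1ccccc1)COCc1ccccc1 | intermediate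
4 | potassium [(benzyloxy)methyl]trifluoroborate | [K+].F[B-](F)(F)COCc1ccccc1 | starting material
5 | (1S,2S)-1,2-dicyclohexylethane-1,2-diol, (S,S)-DICHED | O[C@@H](C1CCCCC1)[C@@H](O)C1CCCCC1 | starting material
6 | (4S,5S)-2-[(benzyloxy)methyl]-4,5-dicyclohexyl-1,3,2-dioxaborolane | C(OCc1ccccc1)B1O[C@@H](C2CCCCC2)[C@H](C2CCCCC2)O1 | intermediate
7 | lithium (4S,5S)-2-[(benzyloxy)methyl]-2-(dichloromethyl)-4,5-dicyclohexyl-1,3,2-dioxaborolan-2-uide | [Li+].ClC(Cl)[B-]1(COCc2ccccc2)O[C@@H](C2CCCCC2)[C@H](C2CCCCC2)O1 | intermediate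
8 | (4S,5S)-2-[(1R)-2-(benzyloxy)-1-chloroethyl]-4,5-dicyclohexyl-1,3,2-dioxaborolane | Cl[C@@H](COCc1ccccc1)B1O[C@@H](C2CCCCC2)[C@H](C2CCCCC2)O1 | intermediate
9 | 4-allyl-2,6-dimethoxyphenol | C=CCc1cc(OC)c(O)c(OC)c1 | starting material
10 | sodium 4-allyl-2,6-dimethoxyphenolate | [Na+].[O-]c1c(OC)cc(CC=C)cc1OC | intermediate
11 | (4S,5S)-2-[(1S)-1-(4-allyl-2,6-dimethoxyphenoxy)-2-(benzyloxy)ethyl]-4,5-dicyclohexyl-1,3,2-dioxaborolane | C=CCc1cc(OC)c(O[C@H](COCc2ccccc2)B2O[C@@H](C3CCCCC3)[C@H](C3CCCCC3)O2)c(OC)c1 | intermediate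
12 | lithium (4S,5S)-2-[(1S)-1-(4-allyl-2,6-dimethoxyphenoxy)-2-(benzyloxy)ethyl]-2-(dichloromethyl)-4,5-dicyclohexyl-1,3,2-dioxaborolan-2-uide | [Li+].ClC(Cl)[B-]1([C@@H](COCc2ccccc2)Oc2c(OC)cc(CC=C)cc2OC)O[C@@H](C2CCCCC2)[C@H](C2CCCCC2)O1 | intermediate
13 | (4S,5S)-2-[(1R,2R)-2-(4-allyl-2,6-dimethoxyphenoxy)-3-(benzyloxy)-1-chloropropyl]-4,5-dicyclohexyl-1,3,2-dioxaborolane | Cl[C@H](B1O[C@@H](C2CCCCC2)[C@H](C2CCCCC2)O1)[C@@H](COCc1ccccc1)Oc1c(OC)cc(CC=C)cc1OC | intermediate
14 | (4-{[1,3-bis(benzyloxy)propan-2-yl]oxy}-3,5-dimethoxyphenyl)magnesium bromide | COc1cc([Mg]Br)cc(OC)c1OC(COCc1ccccc1)COCc1ccccc1 | intermediate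
15 | bromomagnesium (4S,5S)-2-[(1R,2R)-2-(4-allyl-2,6-dimethoxyphenoxy)-3-(benzyloxy)-1-chloropropyl]-2-(4-{[1,3-bis(benzyloxy)propan-2-yl]oxy}-3,5-dimethoxyphenyl)-4,5-dicyclohexyl-1,3,2-dioxaborolan-2-uide | Br[Mg+].Cl[C@H]([B-]1(c2cc(OC)c(OC(COCc3ccccc3)COCc3ccccc3)c(OC)c2)O[C@@H](C2CCCCC2)[C@H](C2CCCCC2)O1)[C@@H](COCc1ccccc1)Oc1c(OC)cc(CC=C)cc1OC | intermediate
16 | (4S,5S)-2-[(1R,2S)-2-(4-allyl-2,6-dimethoxyphenoxy)-3-(benzyloxy)-1-(4-{[1,3-bis(benzyloxy)propan-2-yl]oxy}-3,5-dimethoxyphenyl)propyl]-4,5-dicyclohexyl-1,3,2-dioxaborolane | COc1cc([C@@H](B2O[C@@H](C3CCCCC3)[C@H](C3CCCCC3)O2)[C@@H](COCc2ccccc2)Oc2c(OC)cc(CC=C)cc2OC)cc(OC)c1OC(COCc1ccccc1)COCc1ccccc1 | intermediate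
17 | 9-BBN adduct of 16: the allyl group is CH2CH2CH2–B(9-borabicyclo[3.3.1]nonan-9-yl), the (1R,2S) chain and the (4S,5S) dioxaborolane unchanged | COc1cc([C@@H](B2O[C@@H](C3CCCCC3)[C@H](C3CCCCC3)O2)[C@@H](COCc2ccccc2)Oc2c(OC)cc(CCCB3C4CCCC3CCC4)cc2OC)cc(OC)c1OC(COCc1ccccc1)COCc1ccccc1 | intermediate
18 | (1R,2R)-3-(benzyloxy)-1-(4-{[1,3-bis(benzyloxy)propan-2-yl]oxy}-3,5-dimethoxyphenyl)-2-[4-(3-hydroxypropyl)-2,6-dimethoxyphenoxy]propan-1-ol | COc1cc([C@@H](O)[C@@H](COCc2ccccc2)Oc2c(OC)cc(CCCO)cc2OC)cc(OC)c1OC(COCc1ccccc1)COCc1ccccc1 | intermediate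
19 | (1R,2R)-1-{4-[(1,3-dihydroxypropan-2-yl)oxy]-3,5-dimethoxyphenyl}-2-[4-(3-hydroxypropyl)-2,6-dimethoxyphenoxy]propane-1,3-diol | COc1cc([C@@H](O)[C@@H](CO)Oc2c(OC)cc(CCCO)cc2OC)cc(OC)c1OC(CO)CO | target

**Step count and risks**

Total step count: 8. Longest linear sequence: 7 steps (4/5 → 6 → 8 → 11 → 13 → 16 → 18 → 19); step 1 is the one-step side branch to 3.

Steps most likely to fail:

Step 6. The arylborate 15 may collapse by anti-elimination of boron and the C8 aryloxide faster than ring A shifts to C7, or chloride set free during the reaction may epimerise unreacted 13 at C7. The fallback sets out from 13 and returns at 18; it uses the C7–B bond of 13 as a latent carbonyl group instead of a migration terminus. Buffered oxidation (H2O2, pH 7 phosphate buffer, THF, 0 °C) should convert the α-chloro boronic ester into (R)-2-(4-allyl-2,6-dimethoxyphenoxy)-3-(benzyloxy)propanal F1. Addition of Grignard reagent 14 to this aldehyde, pre-complexed with MgBr2·OEt2 in CH2Cl2 at −78 °C, should run through the five-membered chelate between the carbonyl oxygen and the C8 aryloxy oxygen (supported by an ortho-methoxy group). Attack anti to CH2OBn should then give the threo carbinol (1R,2R)-2-(4-allyl-2,6-dimethoxyphenoxy)-3-(benzyloxy)-1-(4-{[1,3-bis(benzyloxy)propan-2-yl]oxy}-3,5-dimethoxyphenyl)propan-1-ol F2. 9-BBN followed by NaBO3 then turns the allyl group into the 3-hydroxypropyl chain and returns to 18.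

Step 4. Substitution by the hindered, weakly basic 2,6-dimethoxyphenoxide may be slower than chloride exchange at the α-carbon of 8, so that the C8 centre epimerises, or slower than elimination of HCl or benzyloxide. The fallback sets out from 9 and 3 and returns at 19; it makes the C8–O bond on a primary α-halo carbonyl compound and takes both stereocenters from an auxiliary.
- Phenol 9 is alkylated with (S)-4-benzyl-3-(bromoacetyl)-1,3-oxazolidin-2-one (K2CO3, acetone, rt) to (S)-3-[(4-allyl-2,6-dimethoxyphenoxy)acetyl]-4-benzyl-1,3-oxazolidin-2-one F3.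
- Bromide 3 is converted through Grignard reagent 14 and DMF into 4-{[1,3-bis(benzyloxy)propan-2-yl]oxy}-3,5-dimethoxybenzaldehyde F4.
- The dibutylboron (Z)-enolate of F3 (Bu2BOTf, i-Pr2NEt, CH2Cl2, −78 → 0 °C) should add to F4 through the Zimmerman–Traxler chair (Evans syn aldol) to give (S)-4-benzyl-3-[(2S,3R)-2-(4-allyl-2,6-dimethoxyphenoxy)-3-(4-{[1,3-bis(benzyloxy)propan-2-yl]oxy}-3,5-dimethoxyphenyl)-3-hydroxypropanoyl]-1,3-oxazolidin-2-one F5.
- LiBH4 (THF–MeOH, 0 °C) removes the auxiliary and gives (1R,2R)-2-(4-allyl-2,6-dimethoxyphenoxy)-1-(4-{[1,3-bis(benzyloxy)propan-2-yl]oxy}-3,5-dimethoxyphenyl)propane-1,3-diol F6.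
- 9-BBN then NaBO3 gives (1R,2R)-1-(4-{[1,3-bis(benzyloxy)propan-2-yl]oxy}-3,5-dimethoxyphenyl)-2-[4-(3-hydroxypropyl)-2,6-dimethoxyphenoxy]propane-1,3-diol F7.
- Hydrogenolysis (H2, Pd(OH)2/C) of the two benzyl ethers returns to 19.

Step 5. Borate formation and the B→C shift of the bulky α-aryloxyalkyl group may be slow, since the oxygen donors of ring B can bind Li+ and Zn2+; the carbenoid may then decompose or the chloride selection by the diol may erode. The fallback sets out from 11 and returns at 18; it introduces C7 at the CH2 level and defers the stereocenter to a carbonyl addition. Insertion of the unhindered carbenoid LiCH2Cl (BrCH2Cl, n-BuLi, THF, −78 °C → rt) should give (4S,5S)-2-[(2S)-2-(4-allyl-2,6-dimethoxyphenoxy)-3-(benzyloxy)propyl]-4,5-dicyclohexyl-1,3,2-dioxaborolane F8. NaBO3 oxidation gives (S)-2-(4-allyl-2,6-dimethoxyphenoxy)-3-(benzyloxy)propan-1-ol F9. Dess–Martin oxidation gives the aldehyde (R)-2-(4-allyl-2,6-dimethoxyphenoxy)-3-(benzyloxy)propanal F1, which is carried on through the carbinol (1R,2R)-2-(4-allyl-2,6-dimethoxyphenoxy)-3-(benzyloxy)-1-(4-{[1,3-bis(benzyloxy)propan-2-yl]oxy}-3,5-dimethoxyphenyl)propan-1-ol F2 to 18 as described for step 6.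

**Further compounds**

F1 | step 6 | (R)-2-(4-allyl-2,6-dimethoxyphenoxy)-3-(benzyloxy)propanal | O=C[C@@H](COCc1ccccc1)Oc1c(OC)cc(CC=C)cc1OC
F2 | step 6 | (1R,2R)-2-(4-allyl-2,6-dimethoxyphenoxy)-3-(benzyloxy)-1-(4-{[1,3-bis(benzyloxy)propan-2-yl]oxy}-3,5-dimethoxyphenyl)propan-1-ol | COc1cc([C@@H](O)[C@@H](COCc2ccccc2)Oc2c(OC)cc(CC=C)cc2OC)cc(OC)c1OC(COCc1ccccc1)COCc1ccccc1
F3 | step 4 | (S)-3-[(4-allyl-2,6-dimethoxyphenoxy)acetyl]-4-benzyl-1,3-oxazolidin-2-one | C=CCc1cc(OC)c(OCC(=O)N2[C@@H](Cc3ccccc3)COC2=O)c(OC)c1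
F4 | step 4 | 4-{[1,3-bis(benzyloxy)propan-2-yl]oxy}-3,5-dimethoxybenzaldehyde | COc1cc(C=O)cc(OC)c1OC(COCc1ccccc1)COCc1ccccc1
F5 | step 4 | (S)-4-benzyl-3-[(2S,3R)-2-(4-allyl-2,6-dimethoxyphenoxy)-3-(4-{[1,3-bis(benzyloxy)propan-2-yl]oxy}-3,5-dimethoxyphenyl)-3-hydroxypropanoyl]-1,3-oxazolidin-2-one | COc1cc([C@@H](O)[C@H](Oc2c(OC)cc(CC=C)cc2OC)C(=O)N2[C@@H](Cc3ccccc3)COC2=O)cc(OC)c1OC(COCc1ccccc1)COCc1ccccc1
F6 | step 4 | (1R,2R)-2-(4-allyl-2,6-dimethoxyphenoxy)-1-(4-{[1,3-bis(benzyloxy)propan-2-yl]oxy}-3,5-dimethoxyphenyl)propane-1,3-diol | COc1cc([C@@H](O)[C@@H](CO)Oc2c(OC)cc(CC=C)cc2OC)cc(OC)c1OC(COCc1ccccc1)COCc1ccccc1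
F7 | step 4 | (1R,2R)-1-(4-{[1,3-bis(benzyloxy)propan-2-yl]oxy}-3,5-dimethoxyphenyl)-2-[4-(3-hydroxypropyl)-2,6-dimethoxyphenoxy]propane-1,3-diol | COc1cc([C@@H](O)[C@@H](CO)Oc2c(OC)cc(CCCO)cc2OC)cc(OC)c1OC(COCc1ccccc1)COCc1ccccc1
F8 | step 5 | (4S,5S)-2-[(2S)-2-(4-allyl-2,6-dimethoxyphenoxy)-3-(benzyloxy)propyl]-4,5-dicyclohexyl-1,3,2-dioxaborolane | C=CCc1cc(OC)c(O[C@H](COCc2ccccc2)CB2O[C@@H](C3CCCCC3)[C@H](C3CCCCC3)O2)c(OC)c1
F9 | step 5 | (S)-2-(4-allyl-2,6-dimethoxyphenoxy)-3-(benzyloxy)propan-1-ol | C=CCc1cc(OC)c(O[C@H](COCc2ccccc2)CO)c(OC)c1
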